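**Plan**

- Numbering: C1 is the lactone carbonyl, C13 the ethyl-bearing carbinol, and the ring oxygen closes the 14-membered ring. The feature that permits the key step is the Z-trisubstituted ring alkene C11=C12 (C10 cis to C13), which lies between the C10 exo-methylene and C13 and has the Z-1-methylpropenyl pattern of angelic acid.
- Cuts: C11=C12 (ring-closing metathesis), C13–O (ester), C10–vinyl (Stille), C2–C3 (aldol), C6–OMe (from a C6≡C7 alkyne), C5–C6 (acetylide plus epoxide).
- Forward: the C6–C10 alkyne and the C3–C5 epoxide are joined, the alkyne becomes the 6E methyl enol ether, the aldol adds C1–C2, the vinyl group is attached, the acid is esterified with the C12–C13 alcohol, and metathesis closes the only ring. Oxidation at C3 and desilylation finish the synthesis.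
- Stereochemistry: C8 from an Evans alkylation, C4 from a Sharpless epoxidation, C2 from an Evans syn aldol, C13 from a Corey–Bakshi–Shibata reduction. The 6E geometry comes from syn hydroboration and a stereoretentive C–O coupling; the 11Z geometry is copied from angelic acid by stereoretentive metathesis.

Key step: step 21

Remark: the C3 configuration set in step 13 is of no consequence because C3 is oxidised in step 23. The C2 centre of the final β-keto lactone is assumed to hold under the buffered, non-basic conditions of steps 23 and 24.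

**Route**

Step 1
Reactants: 1 (R)-4-benzyl-3-propionyloxazolidin-2-one; 2 2,3-dibromopropene
Product: 4 (R)-4-benzyl-3-[(S)-4-bromo-2-methylpent-4-enoyl]oxazolidin-2-one, via sodium (Z)-enolate of the propionyl imide 3 (not isolated)
Conditions: NaN(SiMe3)2, THF, −78 °C; then 2, −78 → −30 °C
Reagents that add atoms: none
Why: Evans asymmetric alkylation, in which the chelated sodium (Z)-enolate is attacked by the allylic bromide on the face opposite the benzyl group, should set the future C8 as S.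

Step 2
Reactants: 4 (R)-4-benzyl-3-[(S)-4-bromo-2-methylpent-4-enoyl]oxazolidin-2-one
Product: 5 (S)-4-bromo-2-methylpent-4-en-1-ol
Conditions: LiBH4, MeOH (1 equiv), Et2O, 0 °C
Reagents that add atoms: none
Why: Reductive cleavage of the auxiliary (hydride reduction of the exocyclic imide carbonyl) should leave the stereocentre and the 2-bromoalkene untouched.

Step 3
Reactants: 5 (S)-4-bromo-2-methylpent-4-en-1-ol
Product: 7 (S)-2-bromo-4-methylhex-1-en-5-yne, via (S)-4-bromo-2-methylpent-4-enal 6 (not isolated)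
Conditions: Dess–Martin periodinane, NaHCO3, CH2Cl2, 0 °C; filtration; then MeC(O)C(N2)P(O)(OMe)2, K2CO3, MeOH, 0 °C → rt
Reagents that add atoms: dimethyl (1-diazo-2-oxopropyl)phosphonate, CC(=O)C(=[N+]=[N-])P(=O)(OC)OC
Why: Dess–Martin oxidation and Ohira–Bestmann homologation turn the carbinol into the terminal alkyne, and buffered oxidation with carbonate at low temperature should limit epimerisation of the α-methyl aldehyde.

Step 4
Reactants: 8 2-methylenepropane-1,3-diol
Product: 9 2-[(tert-butyldiphenylsilyloxy)methyl]prop-2-en-1-ol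
Conditions: TBDPSCl (0.35 equiv), imidazole, THF, 0 °C
Reagents that add atoms: tert-butyl(chloro)diphenylsilane, CC(C)(C)[Si](Cl)(c1ccccc1)c1ccccc1
Why: Statistical monosilylation of a cheap symmetric diol used in excess should give the mono-ether.

Step 5
Reactants: 9 2-[(tert-butyldiphenylsilyloxy)methyl]prop-2-en-1-ol
Product: 10 [(2R)-2-[(tert-butyldiphenylsilyloxy)methyl]oxiran-2-yl]methanol
Conditions: Ti(OiPr)4 (10 mol%), D-(−)-diisopropyl tartrate (12 mol%), t-BuOOH, 4 Å MS, CH2Cl2, −20 °C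
Reagents that add atoms: tert-butyl hydroperoxide, CC(C)(C)OO
Why: Sharpless asymmetric epoxidation of a 2-substituted allylic alcohol, in which the titanium D-tartrate complex delivers oxygen to one enantiotopic face of the 1,1-disubstituted alkene, should set the quaternary C4; the free hydroxymethyl later becomes C3.

Step 6
Reactants: 10 [(2R)-2-[(tert-butyldiphenylsilyloxy)methyl]oxiran-2-yl]methanol
Product: 11 (2S)-2-[(tert-butyldiphenylsilyloxy)methyl]-2-[(triethylsilyloxy)methyl]oxirane
Conditions: TESCl, imidazole, CH2Cl2, 0 °C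
Reagents that add atoms: chlorotriethylsilane, CC[Si](Cl)(CC)CC
Why: Silylation of the primary alcohol keeps an alkoxide from forming next to the TBDPS ether (silyl migration between the two oxymethyl arms would racemise C4) and installs a group that can later be removed selectively.

Step 7
Reactants: 7 (S)-2-bromo-4-methylhex-1-en-5-yne; 11 (2S)-2-[(tert-butyldiphenylsilyloxy)methyl]-2-[(triethylsilyloxy)methyl]oxirane
Product: 13 (2S,6S)-8-bromo-2-[(tert-butyldiphenylsilyloxy)methyl]-6-methyl-1-(triethylsilyloxy)non-8-en-4-yn-2-ol, via lithium acetylide of the enyne 12 (not isolated)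
Conditions: 7 (1.5 equiv), n-BuLi, THF, −78 °C; BF3·OEt2; then 11, −78 °C
Reagents that add atoms: none
Why: BF3-mediated SN2 opening of the epoxide at its unsubstituted carbon by the lithium acetylide forms C5–C6 without touching C4, and deprotonation of the alkyne by n-BuLi at −78 °C should outrun bromine–lithium exchange at the 2-bromoalkene.

Step 8
Reactants: 13 (2S,6S)-8-bromo-2-[(tert-butyldiphenylsilyloxy)methyl]-6-methyl-1-(triethylsilyloxy)non-8-en-4-yn-2-ol
Product: 14 (2S,6S)-8-bromo-2-[(tert-butyldiphenylsilyloxy)methyl]-6-methyl-1,2-bis(triethylsilyloxy)non-8-en-4-yne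
Conditions: TESOTf, 2,6-lutidine, CH2Cl2, −78 → 0 °C
Reagents that add atoms: triethylsilyl trifluoromethanesulfonate, CC[Si](CC)(CC)OS(=O)(=O)C(F)(F)F
Why: Silylation with the silyl triflate is the standard way to cap a hindered tertiary alcohol.

Step 9
Reactants: 14 (2S,6S)-8-bromo-2-[(tert-butyldiphenylsilyloxy)methyl]-6-methyl-1,2-bis(triethylsilyloxy)non-8-en-4-yne
Product: 15 (2S,4Z,6S)-8-bromo-2-[(tert-butyldiphenylsilyloxy)methyl]-6-methyl-4-(4,4,5,5-tetramethyl-1,3,2-dioxaborolan-2-yl)-1,2-bis(triethylsilyloxy)nona-4,8-diene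
Conditions: HBpin, CuCl (5 mol%), NaOt-Bu (10 mol%), 4,5-bis(diphenylphosphino)-9,9-dimethylxanthene (5 mol%), toluene, rt
Reagents that add atoms: pinacolborane, [H]B1OC(C)(C)C(C)(C)O1
Why: Copper hydride-catalysed syn hydroboration of the internal alkyne should place copper, and after σ-bond metathesis boron, at C6, the carbon nearer the electron-withdrawing C4 silyloxy groups and remote from the α-branched C8, with boron cis to H7 so that C5 and C8 end up cis.

Step 10
Reactants: 15 (2S,4Z,6S)-8-bromo-2-[(tert-butyldiphenylsilyloxy)methyl]-6-methyl-4-(4,4,5,5-tetramethyl-1,3,2-dioxaborolan-2-yl)-1,2-bis(triethylsilyloxy)nona-4,8-diene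
Product: 16 (2S,4E,6S)-8-bromo-2-[(tert-butyldiphenylsilyloxy)methyl]-4-methoxy-6-methyl-1,2-bis(triethylsilyloxy)nona-4,8-diene
Conditions: Cu(OAc)2 (2 equiv), Et3N (4 equiv), MeOH, 4 Å MS, rt
Reagents that add atoms: methanol, CO
Why: Chan–Lam-type oxidative coupling (transmetallation of the alkenyl boronate to divalent copper acetate, then C–O reductive elimination with methanol) should replace boron by methoxy with retention and give the 6E enol ether, the 2-bromoalkene being inert at room temperature.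

Step 11
Reactants: 16 (2S,4E,6S)-8-bromo-2-[(tert-butyldiphenylsilyloxy)methyl]-4-methoxy-6-methyl-1,2-bis(triethylsilyloxy)nona-4,8-diene
Product: 17 (2S,4E,6S)-8-bromo-2-[(tert-butyldiphenylsilyloxy)methyl]-4-methoxy-6-methyl-2-(triethylsilyloxy)nona-4,8-dien-1-ol
Conditions: HF·pyridine, pyridine, THF, 0 °C
Reagents that add atoms: none
Why: Selective fluoride-mediated desilylation should remove the primary triethylsilyl ether well before the tertiary one or the TBDPS ether, and the pyridine buffer protects the enol ether.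

Step 12
Reactants: 17 (2S,4E,6S)-8-bromo-2-[(tert-butyldiphenylsilyloxy)methyl]-4-methoxy-6-methyl-2-(triethylsilyloxy)nona-4,8-dien-1-ol
Product: 18 (2R,4E,6S)-8-bromo-2-[(tert-butyldiphenylsilyloxy)methyl]-4-methoxy-6-methyl-2-(triethylsilyloxy)nona-4,8-dienal
Conditions: Dess–Martin periodinane, NaHCO3, CH2Cl2, 0 °C
Reagents that add atoms: none
Why: Dess–Martin oxidation under bicarbonate buffer is mild enough for the enol ether, and the aldehyde has no α-hydrogen and cannot epimerise.

Step 13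
Reactants: 1 (R)-4-benzyl-3-propionyloxazolidin-2-one; 18 (2R,4E,6S)-8-bromo-2-[(tert-butyldiphenylsilyloxy)methyl]-4-methoxy-6-methyl-2-(triethylsilyloxy)nona-4,8-dienal
Product: 20 (R)-4-benzyl-3-[(2R,3R,4R,6E,8S)-10-bromo-4-[(tert-butyldiphenylsilyloxy)methyl]-3-hydroxy-6-methoxy-2,8-dimethyl-4-(triethylsilyloxy)undeca-6,10-dienoyl]oxazolidin-2-one, via dibutylboron (Z)-enolate of the propionyl imide 19 (not isolated)
Conditions: 1 (1.5 equiv), Bu2BOTf, Et3N, CH2Cl2, −78 → 0 °C; then 18, −78 → 0 °C; pH 7 buffer, MeOH, H2O2, 0 °C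
Reagents that add atoms: none
Why: Evans syn aldol through the boron (Z)-enolate and a Zimmerman–Traxler transition state, in which the (R)-auxiliary fixes C2 as R (and C3 as R, a centre that is oxidised later); the triflate is kept substoichiometric to the imide so that no free Lewis acid meets the enol ether.

Step 14
Reactants: 20 (R)-4-benzyl-3-[(2R,3R,4R,6E,8S)-10-bromo-4-[(tert-butyldiphenylsilyloxy)methyl]-3-hydroxy-6-methoxy-2,8-dimethyl-4-(triethylsilyloxy)undeca-6,10-dienoyl]oxazolidin-2-one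
Product: 21 (R)-4-benzyl-3-[(2R,3R,4R,6E,8S)-10-bromo-4-[(tert-butyldiphenylsilyloxy)methyl]-6-methoxy-2,8-dimethyl-3,4-bis(triethylsilyloxy)undeca-6,10-dienoyl]oxazolidin-2-one
Conditions: TESOTf, 2,6-lutidine, CH2Cl2, −78 → 0 °C
Reagents that add atoms: triethylsilyl trifluoromethanesulfonate, CC[Si](CC)(CC)OS(=O)(=O)C(F)(F)F
Why: Silylation of the secondary carbinol prevents retro-aldol cleavage and lactonisation later and gives a substrate without protic groups for the molybdenum catalyst.

Step 15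
Reactants: 21 (R)-4-benzyl-3-[(2R,3R,4R,6E,8S)-10-bromo-4-[(tert-butyldiphenylsilyloxy)methyl]-6-methoxy-2,8-dimethyl-3,4-bis(triethylsilyloxy)undeca-6,10-dienoyl]oxazolidin-2-one
Product: 22 (R)-4-benzyl-3-[(2R,3R,4R,6E,8S)-4-[(tert-butyldiphenylsilyloxy)methyl]-6-methoxy-2,8-dimethyl-10-methylidene-3,4-bis(triethylsilyloxy)dodeca-6,11-dienoyl]oxazolidin-2-one
Conditions: Bu3SnCH=CH2, Pd2(dba)3 (5 mol%), AsPh3 (20 mol%), CuI (10 mol%), NMP, 40 °C
Reagents that add atoms: tributyl(vinyl)stannane, C=C[Sn](CCCC)(CCCC)CCCC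
Why: Stille coupling of the 2-bromoalkene gives the 2-substituted butadiene, and it is run before the allylic ester exists so that zerovalent palladium cannot ionise it.

Step 16
Reactants: 22 (R)-4-benzyl-3-[(2R,3R,4R,6E,8S)-4-[(tert-butyldiphenylsilyloxy)methyl]-6-methoxy-2,8-dimethyl-10-methylidene-3,4-bis(triethylsilyloxy)dodeca-6,11-dienoyl]oxazolidin-2-one
Product: 24 (2R,3R,4R,6E,8S)-4-[(tert-butyldiphenylsilyloxy)methyl]-6-methoxy-2,8-dimethyl-10-methylidene-3,4-bis(triethylsilyloxy)dodeca-6,11-dienoic acid, via lithium peroxycarboxylate of the diene acid 23 (not isolated)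
Conditions: LiOH, H2O2, THF/H2O, 0 °C; Na2SO3; then NaH2PO4 to pH 5
Reagents that add atoms: hydrogen peroxide, OO
Why: Hydroperoxide cleavage of the imide attacks the exocyclic carbonyl selectively, and sulfite reduces the percarboxylate before acidification so that diene and enol ether never meet a free peracid.

Step 17
Reactants: 25 angelic acid
Product: 26 (Z)-N-methoxy-N,2-dimethylbut-2-enamide
Conditions: MeNH(OMe)·HCl, EDC·HCl, HOBt, N-methylmorpholine, CH2Cl2, 0 °C
Reagents that add atoms: N,O-dimethylhydroxylamine hydrochloride, CNOC.Cl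
Why: Carbodiimide amide coupling through the hydroxybenzotriazole ester at 0 °C is chosen over acid chloride or DMAP activation, which are known to isomerise angelates to tiglates.

Step 18
Reactants: 26 (Z)-N-methoxy-N,2-dimethylbut-2-enamide
Product: 27 (Z)-4-methylhex-4-en-3-one
Conditions: EtMgBr, THF, −20 → 0 °C; cold aqueous NH4Cl
Reagents that add atoms: ethylmagnesium bromide, CC[Mg]Br
Why: Weinreb ketone synthesis, in which the chelated tetrahedral intermediate survives until work-up, should prevent over-addition and conjugate addition.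

Step 19
Reactants: 27 (Z)-4-methylhex-4-en-3-one
Product: 28 (S,Z)-4-methylhex-4-en-3-ol
Conditions: (R)-Me-CBS oxazaborolidine [(R)-1-methyl-3,3-diphenyltetrahydro-1H,3H-pyrrolo[1,2-c][1,3,2]oxazaborole] (20 mol%), BH3·SMe2, THF, −30 °C; MeOH
Reagents that add atoms: none
Why: Corey–Bakshi–Shibata reduction, in which the catalyst–borane complex binds the ketone with the α-branched alkenyl group as the large substituent, should deliver hydride to the face that gives the 3S alcohol.

Step 20
Reactants: 24 (2R,3R,4R,6E,8S)-4-[(tert-butyldiphenylsilyloxy)methyl]-6-methoxy-2,8-dimethyl-10-methylidene-3,4-bis(triethylsilyloxy)dodeca-6,11-dienoic acid; 28 (S,Z)-4-methylhex-4-en-3-ol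
Product: 30 (S,Z)-4-methylhex-4-en-3-yl (2R,3R,4R,6E,8S)-4-[(tert-butyldiphenylsilyloxy)methyl]-6-methoxy-2,8-dimethyl-10-methylidene-3,4-bis(triethylsilyloxy)dodeca-6,11-dienoate, via 2,4,6-trichlorobenzoic mixed anhydride of the diene acid 29 (not isolated)
Conditions: 2,4,6-Cl3C6H2COCl, Et3N, toluene, rt; then 28, DMAP, rt
Reagents that add atoms: none
Why: Yamaguchi esterification (mixed anhydride, then DMAP acyl transfer) couples hindered partners, and the carbinol configuration is retained because its C–O bond is not broken.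

Step 21
Reactants: 30 (S,Z)-4-methylhex-4-en-3-yl (2R,3R,4R,6E,8S)-4-[(tert-butyldiphenylsilyloxy)methyl]-6-methoxy-2,8-dimethyl-10-methylidene-3,4-bis(triethylsilyloxy)dodeca-6,11-dienoate
Product: 31 (2R,3R,4R,6E,8S,11Z,13S)-4-[(tert-butyldiphenylsilyloxy)methyl]-6-methoxy-2,8,12-trimethyl-10-methylidene-3,4-bis(triethylsilyloxy)pentadeca-6,11-dien-13-olide
Conditions: Mo(NC6F5)(CHCMe2Ph)(Cl)(OAr)(MeCN) (10 mol%, OAr = 2,6-bis(2,4,6-triisopropylphenyl)phenoxide), benzene, 1 mM, 22 °C, 100 torr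
Reagents that add atoms: none
Why: Proposed new method: the neophylidene complex should exchange onto the monosubstituted vinyl terminus (the 1,1-disubstituted C10 methylene, the trisubstituted enol ether and the trisubstituted C12 alkene are too hindered to initiate) to give Mo=C11H, which adds intramolecularly across the (Z)-C12=CH(CH3) alkene and cycloreverts to C11=C12 and Mo=CHCH3, the ethylidene leaving as propene after exchange with the next vinyl group. The closest known reaction type is stereoretentive macrocyclic ring-closing metathesis of stereodefined trisubstituted alkenes with molybdenum monoaryloxide chloride alkylidenes; what is new is a 2-substituted butadiene terminus as the partner, so that the trisubstituted alkene is formed inside a conjugated diene from a vinyl-conjugated alkylidene. The 14-membered lactone ring closes end to end by macrocyclic ring-closing metathesis between C11 and C12, favoured over oligomerisation at 1 mM while propene is pumped off. No stereocentre is formed; the alkene geometry is set by the catalyst, because in the metallacyclobutane the C10 substituent of the alkylidene and the methyl of the departing ethylidene both point away from the large terphenoxide toward the small imido ligand, so C10 takes the place of the cap methyl, cis to C13 (11Z). The step needs site selectivity, which the substitution pattern of the other three alkenes secures, and kinetic rather than thermodynamic control of geometry, which follows from stereoretention and from the reluctance of the hindered product diene to re-enter the cycle.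

Step 22
Reactants: 31 (2R,3R,4R,6E,8S,11Z,13S)-4-[(tert-butyldiphenylsilyloxy)methyl]-6-methoxy-2,8,12-trimethyl-10-methylidene-3,4-bis(triethylsilyloxy)pentadeca-6,11-dien-13-olide
Product: 32 (2R,3R,4R,6E,8S,11Z,13S)-4-[(tert-butyldiphenylsilyloxy)methyl]-3-hydroxy-6-methoxy-2,8,12-trimethyl-10-methylidene-4-(triethylsilyloxy)pentadeca-6,11-dien-13-olide
Conditions: HF·pyridine, pyridine, THF, 0 °C
Reagents that add atoms: none
Why: Selective desilylation should cleave the secondary C3 triethylsilyl ether before the tertiary one and the TBDPS ether, and any diol formed by loss of both still converges on the target through steps 23 and 24.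

Step 23
Reactants: 32 (2R,3R,4R,6E,8S,11Z,13S)-4-[(tert-butyldiphenylsilyloxy)methyl]-3-hydroxy-6-methoxy-2,8,12-trimethyl-10-methylidene-4-(triethylsilyloxy)pentadeca-6,11-dien-13-olide
Product: 33 (2R,4R,6E,8S,11Z,13S)-4-[(tert-butyldiphenylsilyloxy)methyl]-6-methoxy-2,8,12-trimethyl-10-methylidene-3-oxo-4-(triethylsilyloxy)pentadeca-6,11-dien-13-olide
Conditions: Dess–Martin periodinane, NaHCO3, CH2Cl2, 0 °C → rt
Reagents that add atoms: none
Why: Dess–Martin oxidation of the C3 carbinol under bicarbonate buffer gives the β-keto lactone under conditions that should not epimerise C2.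

Step 24
Reactants: 33 (2R,4R,6E,8S,11Z,13S)-4-[(tert-butyldiphenylsilyloxy)methyl]-6-methoxy-2,8,12-trimethyl-10-methylidene-3-oxo-4-(triethylsilyloxy)pentadeca-6,11-dien-13-olide
Product: 34 (2R,4R,6E,8S,11Z,13S)-4-hydroxy-4-(hydroxymethyl)-6-methoxy-2,8,12-trimethyl-10-methylidene-3-oxopentadeca-6,11-dien-13-olide (CNP0325854.3)
Conditions: HF·pyridine, pyridine, THF, 0 °C → rt
Reagents that add atoms: none
Why: Fluoride-mediated cleavage of the tertiary triethylsilyl and the TBDPS ether is run with pyridine-buffered HF rather than basic fluoride, because a C4 alkoxide could translactonise onto C1 and unbuffered acid would hydrolyse the enol ether.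

**Compound list**

1 | (R)-4-benzyl-3-propionyloxazolidin-2-one | CCC(=O)N1[C@H](Cc2ccccc2)COC1=O | starting material
2 | 2,3-dibromopropene | BrCC(Br)=C | starting material
3 | sodium (Z)-enolate of 1 (formed in the flask) | C/C=C(\[O-])N1[C@H](Cc2ccccc2)COC1=O.[Na+] | intermediate
4 | (R)-4-benzyl-3-[(S)-4-bromo-2-methylpent-4-enoyl]oxazolidin-2-one | C=C(Br)C[C@H](C)C(=O)N1[C@H](Cc2ccccc2)COC1=O | intermediate
5 | (S)-4-bromo-2-methylpent-4-en-1-ol | C=C(Br)C[C@H](C)CO | intermediate
6 | (S)-4-bromo-2-methylpent-4-enal (formed in the flask) | C=C(Br)C[C@H](C)C=O | intermediate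
7 | (S)-2-bromo-4-methylhex-1-en-5-yne | C=C(Br)C[C@H](C)C#C | intermediate
8 | 2-methylenepropane-1,3-diol | C=C(CO)CO | starting material
9 | 2-[(tert-butyldiphenylsilyloxy)methyl]prop-2-en-1-ol | C=C(CO)CO[Si](c1ccccc1)(c1ccccc1)C(C)(C)C | intermediate
10 | [(2R)-2-[(tert-butyldiphenylsilyloxy)methyl]oxiran-2-yl]methanol | OC[C@]1(CO[Si](c2ccccc2)(c2ccccc2)C(C)(C)C)CO1 | intermediate
11 | (2S)-2-[(tert-butyldiphenylsilyloxy)methyl]-2-[(triethylsilyloxy)methyl]oxirane | CC[Si](CC)(CC)OC[C@]1(CO[Si](c2ccccc2)(c2ccccc2)C(C)(C)C)CO1 | intermediate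
12 | lithium acetylide of 7 (formed in the flask) | [Li]C#C[C@@H](C)CC(Br)=C | intermediate
13 | (2S,6S)-8-bromo-2-[(tert-butyldiphenylsilyloxy)methyl]-6-methyl-1-(triethylsilyloxy)non-8-en-4-yn-2-ol | CC[Si](CC)(CC)OC[C@](O)(CO[Si](c1ccccc1)(c1ccccc1)C(C)(C)C)CC#C[C@@H](C)CC(Br)=C | intermediate
14 | (2S,6S)-8-bromo-2-[(tert-butyldiphenylsilyloxy)methyl]-6-methyl-1,2-bis(triethylsilyloxy)non-8-en-4-yne | CC[Si](CC)(CC)OC[C@](O[Si](CC)(CC)CC)(CO[Si](c1ccccc1)(c1ccccc1)C(C)(C)C)CC#C[C@@H](C)CC(Br)=C | intermediate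
15 | (2S,4Z,6S)-8-bromo-2-[(tert-butyldiphenylsilyloxy)methyl]-6-methyl-4-(4,4,5,5-tetramethyl-1,3,2-dioxaborolan-2-yl)-1,2-bis(triethylsilyloxy)nona-4,8-diene | CC[Si](CC)(CC)OC[C@](O[Si](CC)(CC)CC)(CO[Si](c1ccccc1)(c1ccccc1)C(C)(C)C)C/C(B1OC(C)(C)C(C)(C)O1)=C\[C@@H](C)CC(Br)=C | intermediate
16 | (2S,4E,6S)-8-bromo-2-[(tert-butyldiphenylsilyloxy)methyl]-4-methoxy-6-methyl-1,2-bis(triethylsilyloxy)nona-4,8-diene | CC[Si](CC)(CC)OC[C@](O[Si](CC)(CC)CC)(CO[Si](c1ccccc1)(c1ccccc1)C(C)(C)C)C/C(OC)=C\[C@@H](C)CC(Br)=C | intermediate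
17 | (2S,4E,6S)-8-bromo-2-[(tert-butyldiphenylsilyloxy)methyl]-4-methoxy-6-methyl-2-(triethylsilyloxy)nona-4,8-dien-1-ol | OC[C@](O[Si](CC)(CC)CC)(CO[Si](c1ccccc1)(c1ccccc1)C(C)(C)C)C/C(OC)=C\[C@@H](C)CC(Br)=C | intermediate
18 | (2R,4E,6S)-8-bromo-2-[(tert-butyldiphenylsilyloxy)methyl]-4-methoxy-6-methyl-2-(triethylsilyloxy)nona-4,8-dienal | O=C[C@](O[Si](CC)(CC)CC)(CO[Si](c1ccccc1)(c1ccccc1)C(C)(C)C)C/C(OC)=C\[C@@H](C)CC(Br)=C | intermediate
19 | dibutylboron (Z)-enolate of 1 (formed in the flask) | C/C=C(\OB(CCCC)CCCC)N1[C@H](Cc2ccccc2)COC1=O | intermediate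
20 | (R)-4-benzyl-3-[(2R,3R,4R,6E,8S)-10-bromo-4-[(tert-butyldiphenylsilyloxy)methyl]-3-hydroxy-6-methoxy-2,8-dimethyl-4-(triethylsilyloxy)undeca-6,10-dienoyl]oxazolidin-2-one | O=C(N1[C@H](Cc2ccccc2)COC1=O)[C@H](C)[C@@H](O)[C@](O[Si](CC)(CC)CC)(CO[Si](c3ccccc3)(c3ccccc3)C(C)(C)C)C/C(OC)=C\[C@@H](C)CC(Br)=C | intermediate
21 | (R)-4-benzyl-3-[(2R,3R,4R,6E,8S)-10-bromo-4-[(tert-butyldiphenylsilyloxy)methyl]-6-methoxy-2,8-dimethyl-3,4-bis(triethylsilyloxy)undeca-6,10-dienoyl]oxazolidin-2-one | O=C(N1[C@H](Cc2ccccc2)COC1=O)[C@H](C)[C@@H](O[Si](CC)(CC)CC)[C@](O[Si](CC)(CC)CC)(CO[Si](c3ccccc3)(c3ccccc3)C(C)(C)C)C/C(OC)=C\[C@@H](C)CC(Br)=C | intermediate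
22 | (R)-4-benzyl-3-[(2R,3R,4R,6E,8S)-4-[(tert-butyldiphenylsilyloxy)methyl]-6-methoxy-2,8-dimethyl-10-methylidene-3,4-bis(triethylsilyloxy)dodeca-6,11-dienoyl]oxazolidin-2-one | O=C(N1[C@H](Cc2ccccc2)COC1=O)[C@H](C)[C@@H](O[Si](CC)(CC)CC)[C@](O[Si](CC)(CC)CC)(CO[Si](c3ccccc3)(c3ccccc3)C(C)(C)C)C/C(OC)=C\[C@@H](C)CC(=C)C=C | intermediate
23 | lithium peroxycarboxylate corresponding to acid 24 (formed in the flask) | [Li+].[O-]OC(=O)[C@H](C)[C@@H](O[Si](CC)(CC)CC)[C@](O[Si](CC)(CC)CC)(CO[Si](c1ccccc1)(c1ccccc1)C(C)(C)C)C/C(OC)=C\[C@@H](C)CC(=C)C=C | intermediate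
24 | (2R,3R,4R,6E,8S)-4-[(tert-butyldiphenylsilyloxy)methyl]-6-methoxy-2,8-dimethyl-10-methylidene-3,4-bis(triethylsilyloxy)dodeca-6,11-dienoic acid | OC(=O)[C@H](C)[C@@H](O[Si](CC)(CC)CC)[C@](O[Si](CC)(CC)CC)(CO[Si](c1ccccc1)(c1ccccc1)C(C)(C)C)C/C(OC)=C\[C@@H](C)CC(=C)C=C | intermediate
25 | angelic acid, (Z)-2-methylbut-2-enoic acid | C/C=C(/C)C(=O)O | starting material
26 | (Z)-N-methoxy-N,2-dimethylbut-2-enamide | C/C=C(/C)C(=O)N(C)OC | intermediate
27 | (Z)-4-methylhex-4-en-3-one | C/C=C(/C)C(=O)CC | intermediate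
28 | (S,Z)-4-methylhex-4-en-3-ol | C/C=C(/C)[C@H](CC)O | intermediate
29 | mixed anhydride of acid 24 and 2,4,6-trichlorobenzoic acid (formed in the flask) | O=C(OC(=O)c1c(Cl)cc(Cl)cc1Cl)[C@H](C)[C@@H](O[Si](CC)(CC)CC)[C@](O[Si](CC)(CC)CC)(CO[Si](c2ccccc2)(c2ccccc2)C(C)(C)C)C/C(OC)=C\[C@@H](C)CC(=C)C=C | intermediate
30 | (S,Z)-4-methylhex-4-en-3-yl (2R,3R,4R,6E,8S)-4-[(tert-butyldiphenylsilyloxy)methyl]-6-methoxy-2,8-dimethyl-10-methylidene-3,4-bis(triethylsilyloxy)dodeca-6,11-dienoate | C/C=C(/C)[C@H](CC)OC(=O)[C@H](C)[C@@H](O[Si](CC)(CC)CC)[C@](O[Si](CC)(CC)CC)(CO[Si](c1ccccc1)(c1ccccc1)C(C)(C)C)C/C(OC)=C\[C@@H](C)CC(=C)C=C | intermediate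
31 | (2R,3R,4R,6E,8S,11Z,13S)-4-[(tert-butyldiphenylsilyloxy)methyl]-6-methoxy-2,8,12-trimethyl-10-methylidene-3,4-bis(triethylsilyloxy)pentadeca-6,11-dien-13-olide | C=C1/C=C(/C)[C@H](CC)OC(=O)[C@H](C)[C@@H](O[Si](CC)(CC)CC)[C@](O[Si](CC)(CC)CC)(CO[Si](c2ccccc2)(c2ccccc2)C(C)(C)C)C/C(OC)=C\[C@@H](C)C1 | intermediate
32 | (2R,3R,4R,6E,8S,11Z,13S)-4-[(tert-butyldiphenylsilyloxy)methyl]-3-hydroxy-6-methoxy-2,8,12-trimethyl-10-methylidene-4-(triethylsilyloxy)pentadeca-6,11-dien-13-olide | C=C1/C=C(/C)[C@H](CC)OC(=O)[C@H](C)[C@@H](O)[C@](O[Si](CC)(CC)CC)(CO[Si](c2ccccc2)(c2ccccc2)C(C)(C)C)C/C(OC)=C\[C@@H](C)C1 | intermediate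
33 | (2R,4R,6E,8S,11Z,13S)-4-[(tert-butyldiphenylsilyloxy)methyl]-6-methoxy-2,8,12-trimethyl-10-methylidene-3-oxo-4-(triethylsilyloxy)pentadeca-6,11-dien-13-olide | C=C1/C=C(/C)[C@H](CC)OC(=O)[C@H](C)C(=O)[C@](O[Si](CC)(CC)CC)(CO[Si](c2ccccc2)(c2ccccc2)C(C)(C)C)C/C(OC)=C\[C@@H](C)C1 | intermediate
34 | (2R,4R,6E,8S,11Z,13S)-4-hydroxy-4-(hydroxymethyl)-6-methoxy-2,8,12-trimethyl-10-methylidene-3-oxopentadeca-6,11-dien-13-olide | C=C1/C=C(/C)[C@H](CC)OC(=O)[C@H](C)C(=O)[C@](O)(CO)C/C(OC)=C\[C@@H](C)C1 | target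

**Count and risks**

Total steps: 24. Longest linear sequence: 18 steps (steps 4–16 and 20–24 from 8, or equally steps 1–3, 7–16 and 20–24 from 1).

Steps most likely to fail:

1. Step 21 (ring-closing metathesis). The vinyl-conjugated alkylidene formed at the diene terminus may be too unreactive toward the hindered trisubstituted alkene, so that oligomerisation through the vinyl group, or erosion of geometry by slower non-retentive pathways, outruns ring closure. The fallback builds the diene by cross-coupling and closes the ring at the ester; it sets out from 21 and comes back at 31. Purchased (S)-pent-1-yn-3-ol undergoes hydroxyl-directed anti carbomagnesiation (MeMgBr, CuI cat., Et2O/THF) and iodine quench to give (S,Z)-1-iodo-2-methylpent-1-en-3-ol F1. Iodine–lithium exchange (t-BuLi, Et2O, −78 °C) and Bu3SnCl give (S,Z)-2-methyl-1-(tributylstannyl)pent-1-en-3-ol F2. Stille coupling of F2 with bromide 21 (Pd2(dba)3, AsPh3, CuI, NMP) forms the C10–C11 bond with retention and gives the hydroxy imide F3. LiOH/H2O2 then converts F3 through its lithium peroxycarboxylate F4 (reduced by Na2SO3) into the seco hydroxy acid F5. Shiina macrolactonisation of F5 (2-methyl-6-nitrobenzoic anhydride, DMAP, toluene, high dilution) gives 31. The 11Z geometry then rests on the configurationally stable alkenylstannane.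

2. Step 9 (copper hydride hydroboration). Hydrocupration may place copper at C7 instead of C6, because a neopentyl-type and an α-branched alkyne terminus differ little; the methoxy group would then end up on the wrong carbon. The fallback fixes the regiochemistry with a tether; it sets out from 13 and comes back at 16, and it also avoids steps 8 and 10. Alcohol 13 is silylated with (HMe2Si)2NH to the dimethylsilyl ether F6, which with Pt2[(CH2=CHSiMe2)2O]3 undergoes intramolecular syn hydrosilylation (5-exo-dig) to the oxasilolane F7, silicon being bound to C6 by the tether length and cis to H7. Iododesilylation with retention (N-iodosuccinimide, (CF3)2CHOH, 0 °C; then K2CO3, MeOH) gives the alkenyl iodide F8. TESOTf and 2,6-lutidine give its tertiary silyl ether F9. Copper-catalysed coupling with methanol (CuI, 3,4,7,8-tetramethyl-1,10-phenanthroline, Cs2CO3, MeOH/toluene, 80 °C) then gives 16 with retention, the alkenyl iodide reacting well before the 2-bromoalkene.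

3. Step 17 (activation of angelic acid). Reversible conjugate addition of nucleophiles to the activated acyl species can isomerise the Z alkene to the E (tiglate) geometry, and the stereoretentive ring closure would copy that error into the macrocycle. The fallback avoids carboxyl activation; it sets out from 25 and comes back at 27 without any new isolated compound (F0). Acid 25 is converted into its lithium salt with LiH in Et2O and treated with EtLi at −78 → 0 °C. The geminal dilithium alkoxide collapses to ketone 27 only on inverse quench into cold aqueous NH4Cl, so no acyl derivative able to isomerise is present.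

**Further compounds**

F1 | step 21 | (S,Z)-1-iodo-2-methylpent-1-en-3-ol | I/C=C(/C)[C@H](CC)O
F2 | step 21 | (S,Z)-2-methyl-1-(tributylstannyl)pent-1-en-3-ol | CCCC[Sn](CCCC)(CCCC)/C=C(/C)[C@H](CC)O
F3 | step 21 | (R)-4-benzyl-3-[(2R,3R,4R,6E,8S,11Z,13S)-4-[(tert-butyldiphenylsilyloxy)methyl]-13-hydroxy-6-methoxy-2,8,12-trimethyl-10-methylidene-3,4-bis(triethylsilyloxy)pentadeca-6,11-dienoyl]oxazolidin-2-one | O=C(N1[C@H](Cc2ccccc2)COC1=O)[C@H](C)[C@@H](O[Si](CC)(CC)CC)[C@](O[Si](CC)(CC)CC)(CO[Si](c3ccccc3)(c3ccccc3)C(C)(C)C)C/C(OC)=C\[C@@H](C)CC(=C)/C=C(/C)[C@H](CC)O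
F4 | step 21 | lithium peroxycarboxylate corresponding to acid F5 | [Li+].[O-]OC(=O)[C@H](C)[C@@H](O[Si](CC)(CC)CC)[C@](O[Si](CC)(CC)CC)(CO[Si](c1ccccc1)(c1ccccc1)C(C)(C)C)C/C(OC)=C\[C@@H](C)CC(=C)/C=C(/C)[C@H](CC)O
F5 | step 21 | (2R,3R,4R,6E,8S,11Z,13S)-4-[(tert-butyldiphenylsilyloxy)methyl]-13-hydroxy-6-methoxy-2,8,12-trimethyl-10-methylidene-3,4-bis(triethylsilyloxy)pentadeca-6,11-dienoic acid | OC(=O)[C@H](C)[C@@H](O[Si](CC)(CC)CC)[C@](O[Si](CC)(CC)CC)(CO[Si](c1ccccc1)(c1ccccc1)C(C)(C)C)C/C(OC)=C\[C@@H](C)CC(=C)/C=C(/C)[C@H](CC)O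
F6 | step 9 | dimethylsilyl ether of 13 at the tertiary hydroxyl | CC[Si](CC)(CC)OC[C@](O[SiH](C)C)(CO[Si](c1ccccc1)(c1ccccc1)C(C)(C)C)CC#C[C@@H](C)CC(Br)=C
F7 | step 9 | (3E,5S)-3-[(2S)-4-bromo-2-methylpent-4-en-1-ylidene]-5-[(tert-butyldiphenylsilyloxy)methyl]-2,2-dimethyl-5-[(triethylsilyloxy)methyl]-1,2-oxasilolane | CC[Si](CC)(CC)OC[C@]1(CO[Si](c2ccccc2)(c2ccccc2)C(C)(C)C)C/C(=C\[C@@H](C)CC(Br)=C)[Si](C)(C)O1
F8 | step 9 | (2S,4E,6S)-8-bromo-2-[(tert-butyldiphenylsilyloxy)methyl]-4-iodo-6-methyl-1-(triethylsilyloxy)nona-4,8-dien-2-ol | CC[Si](CC)(CC)OC[C@](O)(CO[Si](c1ccccc1)(c1ccccc1)C(C)(C)C)C/C(I)=C\[C@@H](C)CC(Br)=C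
F9 | step 9 | (2S,4E,6S)-8-bromo-2-[(tert-butyldiphenylsilyloxy)methyl]-4-iodo-6-methyl-1,2-bis(triethylsilyloxy)nona-4,8-diene | CC[Si](CC)(CC)OC[C@](O[Si](CC)(CC)CC)(CO[Si](c1ccccc1)(c1ccccc1)C(C)(C)C)C/C(I)=C\[C@@H](C)CC(Br)=C
F0 | step 17 | none | none
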